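**Retrosynthetic overview**
1. Target 13 ⇒ pyran C–O bond (C8a–O–C2, last ring formed, sets C2) by catalyst-controlled oxa-6π closure of the 1-oxatriene from hydroxyquinone 10 and enal 7; the same operation makes C4–C4a by Knoevenagel condensation.
2. Enal 7 ⇒ methyl ketone 5 (formyl-olefination) ⇒ enone 4 (conjugate reduction) ⇒ aldehyde 3 (Horner–Wadsworth–Emmons).
3. Aldehyde 3 (cyclohexene ring, first ring formed, both ring stereocentres) ⇒ enantioselective Diels–Alder of (E)-3-methylpenta-1,3-diene 1 with methacrolein 2.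
4. Hydroxyquinone 10 ⇒ 2,5-dimethoxy-1,4-benzoquinone 8 (mono-hydrolysis); the quinone ring is bought.

Assumption: the facial sense of the chiral catalyst in step 1 follows the accepted pre-transition-state model, the sense in step 6 is fixed by one trial with both catalyst antipodes, and both antipodes of each catalyst are available.

Note: the ring descriptors change along the route (1R,2S in 3, 1S,2S in 4, 1S,2R from 5 on) only because the CIP priorities of the side chain change; the spatial arrangement is the same throughout.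

**Step 1**
Reactants: 1 (3E)-3-methylpenta-1,3-diene; 2 methacrolein
Product: 3 (1R,2S)-1,2,3-trimethylcyclohex-3-ene-1-carbaldehyde
Conditions: diene used as the commercial E/Z mixture (3 equiv), (R)-tetrahydro-1-(2-methylphenyl)-3,3-diphenyl-1H,3H-pyrrolo[1,2-c][1,3,2]oxazaborole (10 mol %), Tf2NH (8 mol %), CH2Cl2, –78 → –40 °C
Reagents that add atoms: none
Why: Enantioselective Lewis-acid-catalysed Diels–Alder reaction in which the triflimide-activated oxazaborolidinium binds s-trans methacrolein and leaves its Cα Si face open, only the E diene reaches the s-cis form, its methyl-bearing terminus bonds to the quaternary carbon (ortho directive of the terminal methyl) and the formyl-endo transition state puts CHO cis to the C2 methyl, which sets C1 and C2 together.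

**Step 2**
Reactants: 3 (1R,2S)-1,2,3-trimethylcyclohex-3-ene-1-carbaldehyde
Product: 4 (3E)-4-[(1S,2S)-1,2,3-trimethylcyclohex-3-en-1-yl]but-3-en-2-one
Conditions: dimethyl (2-oxopropyl)phosphonate, NaH, THF, 0 → 50 °C
Reagents that add atoms: dimethyl (2-oxopropyl)phosphonate, COP(=O)(CC(C)=O)OC
Why: Horner–Wadsworth–Emmons olefination of a non-enolisable aldehyde with a stabilised keto-phosphonate gives the E enone and touches no stereocentre.

**Step 3**
Reactants: 4 (3E)-4-[(1S,2S)-1,2,3-trimethylcyclohex-3-en-1-yl]but-3-en-2-one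
Product: 5 4-[(1S,2R)-1,2,3-trimethylcyclohex-3-en-1-yl]butan-2-one
Conditions: Cu(OAc)2·H2O (5 mol %), 1,2-bis(diphenylphosphino)benzene (5 mol %), (EtO)2MeSiH (1.5 equiv), t-BuOH (1.5 equiv), toluene, 0 °C → rt
Reagents that add atoms: none
Why: Phosphine-ligated CuH 1,4-reduction (Stryker-type conjugate reduction) is selective for the enone C=C over the isolated trisubstituted ring alkene, and t-BuOH protonates the copper enolate before the ketone is reduced.

**Step 4**
Reactants: 5 4-[(1S,2R)-1,2,3-trimethylcyclohex-3-en-1-yl]butan-2-one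
Product: 7 (2E)-3-methyl-5-[(1S,2R)-1,2,3-trimethylcyclohex-3-en-1-yl]pent-2-enal, via N-cyclohexyl unsaturated aldimine 6 (not isolated)
Conditions: diethyl [2-(cyclohexylamino)ethenyl]phosphonate, NaH, THF, 0 °C → rt, then 5, rt → 40 °C; then aq. oxalic acid/toluene, rt; E isomer separated from Z on SiO2
Reagents that add atoms: diethyl [(E)-2-(cyclohexylamino)ethenyl]phosphonate, CCOP(=O)(/C=C/NC1CCCCC1)OCC; water, O
Why: Nagata formyl-olefination (Horner–Wittig reaction of the metallated enamine phosphonate, then imine hydrolysis) turns the methyl ketone directly into the trisubstituted enal as an E/Z mixture (E major, about 2–3:1 expected), from which the E isomer is isolated and the Z isomer re-equilibrated.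

**Step 5**
Reactants: 8 2,5-dimethoxy-1,4-benzoquinone
Product: 10 2-hydroxy-5-methoxy-1,4-benzoquinone, via sodium quinonolate 9 (not isolated)
Conditions: NaOH (1.05 equiv), H2O/THF, 0 °C → rt; then 1 M HCl
Reagents that add atoms: sodium hydroxide, [Na+].[OH-]
Why: Addition–elimination of hydroxide at one vinylogous ester (saponification) stops after the first methoxy group because the hydroxyquinone anion formed is deactivated toward a second attack.

**Step 6**
Reactants: 7 (2E)-3-methyl-5-[(1S,2R)-1,2,3-trimethylcyclohex-3-en-1-yl]pent-2-enal; 10 2-hydroxy-5-methoxy-1,4-benzoquinone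
Product: 13 (2S)-6-methoxy-2-methyl-2-{2-[(1S,2R)-1,2,3-trimethylcyclohex-3-en-1-yl]ethyl}-2H-chromene-5,8-dione, via aldol adduct 11 (not isolated), via 1-oxatriene 12 (not isolated)
Conditions: hydroxyquinone in 1.3-fold excess, (R)-3,3′-bis(2,4,6-triisopropylphenyl)-1,1′-binaphthyl-2,2′-diyl N-(trifluoromethylsulfonyl)phosphoramide (5 mol %), 5 Å molecular sieves, CH2Cl2, –30 °C, 48 h
Reagents that add atoms: none
Why: Proposed new method: a chiral-Brønsted-acid-controlled Knoevenagel/oxa-6π annulation of a hydroxyquinone, in which the phosphoramide (far more acidic than 10, so it outruns self-catalysis) activates 7 for attack by the enol carbon of 10 to give 11, dehydration gives the O-protonated oxatriene 12 as a contact ion pair with the chiral anion, and the disrotatory C–O closure (methyl inside, side chain outside, fixed by the E alkene) runs through the one helical sense that fits between the 3,3′-aryl walls, giving the (2S) centre and, by closure through the oxygen of the former C–OH carbon, the para-quinone; the closest known reactions are the racemic amine- or acid-mediated formal [3+3] annulation of hydroxyquinones with enals and chiral N-triflylphosphoramide-controlled torquoselective Nazarov electrocyclisations.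

**Compound list**
1 | (3E)-3-methylpenta-1,3-diene | C=C/C(C)=C/C | starting material
2 | methacrolein (2-methylprop-2-enal) | CC(=C)C=O | starting material
3 | (1R,2S)-1,2,3-trimethylcyclohex-3-ene-1-carbaldehyde (CHO cis to the C2 methyl) | O=C[C@]1(C)CCC=C(C)[C@@H]1C | intermediate
4 | (3E)-4-[(1S,2S)-1,2,3-trimethylcyclohex-3-en-1-yl]but-3-en-2-one | CC(=O)/C=C/[C@]1(C)CCC=C(C)[C@@H]1C | intermediate
5 | 4-[(1S,2R)-1,2,3-trimethylcyclohex-3-en-1-yl]butan-2-one | CC(=O)CC[C@]1(C)CCC=C(C)[C@@H]1C | intermediate
6 | (2E)-N-cyclohexyl-3-methyl-5-[(1S,2R)-1,2,3-trimethylcyclohex-3-en-1-yl]pent-2-en-1-imine (not isolated) | C1CCCCC1N=C/C=C(C)/CC[C@]2(C)CCC=C(C)[C@@H]2C | intermediate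
7 | (2E)-3-methyl-5-[(1S,2R)-1,2,3-trimethylcyclohex-3-en-1-yl]pent-2-enal | O=C/C=C(C)/CC[C@]1(C)CCC=C(C)[C@@H]1C | intermediate
8 | 2,5-dimethoxy-1,4-benzoquinone | COC1=CC(=O)C(OC)=CC1=O | starting material
9 | sodium 4-methoxy-3,6-dioxocyclohexa-1,4-dien-1-olate (not isolated) | COC1=CC(=O)C([O-])=CC1=O.[Na+] | intermediate
10 | 2-hydroxy-5-methoxy-1,4-benzoquinone | COC1=CC(=O)C(O)=CC1=O | intermediate
11 | 2-hydroxy-3-{(2E)-1-hydroxy-3-methyl-5-[(1S,2R)-1,2,3-trimethylcyclohex-3-en-1-yl]pent-2-en-1-yl}-5-methoxy-1,4-benzoquinone (both carbinol epimers, not isolated) | COC1=CC(=O)C(O)=C(C(O)/C=C(C)/CC[C@]2(C)CCC=C(C)[C@@H]2C)C1=O | intermediate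
12 | 5-methoxy-3-{(2E)-3-methyl-5-[(1S,2R)-1,2,3-trimethylcyclohex-3-en-1-yl]pent-2-en-1-ylidene}cyclohex-5-ene-1,2,4-trione (not isolated) | COC1=CC(=O)C(=O)C(=C/C=C(C)/CC[C@]2(C)CCC=C(C)[C@@H]2C)C1=O | intermediate
13 | (2S)-6-methoxy-2-methyl-2-{2-[(1S,2R)-1,2,3-trimethylcyclohex-3-en-1-yl]ethyl}-2H-chromene-5,8-dione | COC1=CC(=O)C2=C(C=C[C@](C)(CC[C@]3(C)CCC=C(C)[C@@H]3C)O2)C1=O | target

**Totals and risks**
Total steps: 6. Longest linear sequence: 5 (steps 1, 2, 3, 4, 6).

The step most likely to fail is step 6, the proposed new step. The risks are low diastereoselectivity at C2, acid-induced cyclisation of the enal or oxatriene onto the ring alkene, and formation of the ortho-quinone isomer. The fallback uses known chemistry and sets out from 7 and 10 (the E/Z mixture of the enal may be used). Ethylenediammonium diacetate (10 mol %) in toluene at 60 °C effects the ordinary Knoevenagel/oxa-6π annulation without stereocontrol. It gives 13 together with its C2 epimer, (2R)-6-methoxy-2-methyl-2-{2-[(1S,2R)-1,2,3-trimethylcyclohex-3-en-1-yl]ethyl}-2H-chromene-5,8-dione F1, in about equal amounts. The two are separated by preparative HPLC on cellulose tris(3,5-dimethylphenylcarbamate), which returns the route at 13.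

The second risk is step 1. The terminal and internal methyl groups of the diene direct regiochemistry in opposite senses, and endo/exo selectivity and ee with this diene are not assured. The fallback replaces asymmetric catalysis by resolution and sets out from 1 and 2. Me2AlCl (0.2 equiv) in CH2Cl2 at –78 → –20 °C, the small achiral Lewis acid that maximises ortho/endo selectivity, gives 3 as the racemate, that is, together with its enantiomer (1S,2R)-1,2,3-trimethylcyclohex-3-ene-1-carbaldehyde F2. Condensation with (1R,2R)-N,N′-dimethyl-1,2-diphenylethane-1,2-diamine (4 Å molecular sieves, CH2Cl2) gives two diastereomeric aminals. These are (4R,5R)-1,3-dimethyl-4,5-diphenyl-2-[(1R,2S)-1,2,3-trimethylcyclohex-3-en-1-yl]imidazolidine F3 (from 3) and (4R,5R)-1,3-dimethyl-4,5-diphenyl-2-[(1S,2R)-1,2,3-trimethylcyclohex-3-en-1-yl]imidazolidine F4 (from F2). They are separated by chromatography on Et3N-deactivated silica, and hydrolysis of F3 (0.5 M HCl, Et2O, 0 °C) returns the route at 3.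

The third risk is step 4, through enolisation of the methyl ketone and a modest E/Z ratio. The fallback builds the alkene at the ester oxidation level and sets out from 5. Triethyl phosphonoacetate with NaH in THF gives ethyl (2E)-3-methyl-5-[(1S,2R)-1,2,3-trimethylcyclohex-3-en-1-yl]pent-2-enoate F5, typically E/Z about 4–5:1 and separable. i-Bu2AlH in CH2Cl2 at –78 °C then gives (2E)-3-methyl-5-[(1S,2R)-1,2,3-trimethylcyclohex-3-en-1-yl]pent-2-en-1-ol F6, and MnO2 in CH2Cl2 returns the route at 7.

**Further compounds**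
F1 | step 6 | (2R)-6-methoxy-2-methyl-2-{2-[(1S,2R)-1,2,3-trimethylcyclohex-3-en-1-yl]ethyl}-2H-chromene-5,8-dione | COC1=CC(=O)C2=C(C=C[C@@](C)(CC[C@]3(C)CCC=C(C)[C@@H]3C)O2)C1=O
F2 | step 1 | (1S,2R)-1,2,3-trimethylcyclohex-3-ene-1-carbaldehyde | O=C[C@@]1(C)CCC=C(C)[C@H]1C
F3 | step 1 | (4R,5R)-1,3-dimethyl-4,5-diphenyl-2-[(1R,2S)-1,2,3-trimethylcyclohex-3-en-1-yl]imidazolidine | CN1[C@H](c2ccccc2)[C@H](N(C)C1[C@]3(C)CCC=C(C)[C@@H]3C)c2ccccc2
F4 | step 1 | (4R,5R)-1,3-dimethyl-4,5-diphenyl-2-[(1S,2R)-1,2,3-trimethylcyclohex-3-en-1-yl]imidazolidine | CN1[C@H](c2ccccc2)[C@H](N(C)C1[C@@]3(C)CCC=C(C)[C@H]3C)c2ccccc2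
F5 | step 4 | ethyl (2E)-3-methyl-5-[(1S,2R)-1,2,3-trimethylcyclohex-3-en-1-yl]pent-2-enoate | CCOC(=O)/C=C(C)/CC[C@]1(C)CCC=C(C)[C@@H]1C
F6 | step 4 | (2E)-3-methyl-5-[(1S,2R)-1,2,3-trimethylcyclohex-3-en-1-yl]pent-2-en-1-ol | OC/C=C(C)/CC[C@]1(C)CCC=C(C)[C@@H]1C
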